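## The problem

The target 23 is a tridepside: three benzoate rings joined head to tail by two aryl ester bonds, the carboxyl of ring A to O4 of ring B and the carboxyl of ring B to O4 of ring C, with ring C ending in a free acid. Rings B and C are plain orsellinic acid units, so the chain is built by two phenol acylations, each at an unchelated para hydroxyl beside a hydrogen-bonded ortho hydroxyl. There is no stereocentre, so all control is positional. The aryl ester links are activated esters and will not survive hydroxide, alkoxide or amines. The ring A catechol (C3, C4) oxidises in base and air, the C6 methoxy group lies ortho to the ring A carbonyl and would be stripped by BCl3 or AlCl3, and the salicylic-type acids lose CO2 in hot acid. The last step therefore has to be neutral, which means hydrogenolysis of benzyl groups, and every earlier protecting-group choice follows from that. The hard part is ring A, a pentasubstituted benzene (C1 carboxyl, C2 methyl, C3 OH, C4 OH, C5 H, C6 OMe) whose three oxygens must be told apart. The enabling feature is that the C3 and C6 oxygens are para, C4 carries a third oxygen and C5 is unsubstituted: C6–C5–C4–C3 is the carbon chain of a 3-alkoxycyclobutenedione without a C4 substituent, and C2 (with its methyl) and C1 (with its carboxyl) are the two alkene carbons of a but-2-enoate.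

## Retrosynthesis

**Protecting groups.** Target 23 is traced back to the tribenzyl compound 22, which carries benzyl ethers on the ring A catechol and a benzyl ester on ring C. No skeletal bond is cut. Benzyl is chosen over acid- or fluoride-labile groups because hydrogenolysis is the one deprotection that leaves two aryl esters, a catechol and an ortho-carbonyl methyl ether untouched. The forward step only has to be clean.

**Ring B–ring C ester.** The C–O bond between the ring B carbonyl and O4 of ring C is cut, giving the ring A–ring B acid 19 and benzyl orsellinate 21 (one step from orsellinic acid 20). The alternative order, acylating a preformed ring B–ring C didepside with the ring A acid, would need a ring B acid whose 4-hydroxyl is masked orthogonally to benzyl, at a cost of several steps. The forward acylation has to pick the unchelated 4-hydroxyl of 21 and tolerate the hydrogen-bonded ortho hydroxyl of 19.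

**Ring B carboxyl and ring A–ring B ester.** Acid 19 is traced to aldehyde 18, and the ester C–O bond between the ring A carbonyl and O4 of ring B is then cut to give acid 16 and commercial 2,4-dihydroxy-6-methylbenzaldehyde 17. Carrying ring B as an aldehyde means its future carboxyl cannot compete as an acyl donor, so ring B needs no protecting group at all. The forward steps need an activation strong enough for the di-ortho-substituted acid 16 and an aldehyde oxidation that does not chlorinate a phenolic ring.

**Ring A functional-group changes.** Acid 16 goes back through tert-butyl ester 15 and silyl ether 14 to phenol 13. No carbon–carbon bond is cut. In 13 the three oxygens are distinct by origin: C6 is a free phenol, C4 a benzyl ether and C3 a silyl ether. Methylation therefore needs no selectivity, the silyl group is exchanged for benzyl, and the tert-butyl ester is cleaved by acid, not by saponification of a hindered benzoate. An isopropyl ether at C4 would have to be removed with a boron halide and the catechol re-benzylated through a free trihydroxy acid. That is why the C4 oxygen carries benzyl from the first step.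

**Key disconnection.** Ring A of 13 is opened at the C1–C6 bond to dienylketene 11 (via its keto tautomer 12), and 11 is closed back across C6 and C3 to the cyclobutenone 10. Other cuts through ring A (polyketide-type folds, Michael–Dieckmann) give resorcinols whose oxygens are differentiated only by chelation, or rings at the wrong oxidation level. This cut delivers all five substituents at the aromatic level from a four-carbon and a two-carbon piece. The forward reaction must open the four-membered ring with the alkenyl arm turned toward the ketene.

**Carbinol–alkene bond.** The bond between the carbinol carbon of 10 (future C3) and the alkene carbon (future C2) is cut, giving the benzyl semisquarate 5 and the alkenylmagnesium reagent 8, made from the (Z)-iodoenoate 7. Addition must go to the ketone carbonyl of 5 and not to its vinylogous ester carbonyl. The alkoxide 9 must be silylated before it can lactonise onto the cis ester, which is why the ester is tert-butyl.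

**Starting materials.** Dione 5 comes from dibenzyl squarate 3 by replacing one benzyloxy group with hydrogen (hydride reduction to carbinol 4, then acid-induced carbonyl transposition). Diester 3 comes from squaric acid 1 and two molecules of benzyl alcohol 2, one for each acidic hydroxyl. Iodide 7 comes from tert-butyl but-2-ynoate 6 by anti addition of hydrogen iodide.

## Roads not taken

**Alternative 1:** The cut runs through ring B and the ring B–ring C ester: ring B is unfolded to an open 3,5,7-triketo ester. In the forward direction the diketo-dioxinone A2, heated with benzyl orsellinate 21, would fragment to an acylketene that the 4-hydroxyl of 21 traps. The resulting aryl trioxooctanoate would fold by aldol condensation (C2 onto the C7 ketone) and aromatise to benzyl lecanorate A1.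
- Merits: ring B and the ester to ring C form in one operation, ring B needs no protecting group, and A1 has the free 4-hydroxyl that acid 16 requires. A1 plus 16 would give 22 directly, replacing steps 9, 10 and 12 by one coupling. In convergence this road is better than the chosen end game.
- Weak points: the aryl β-keto ester can expel the phenoxide again or be cleaved under the aldol conditions. A2 needs its own synthesis of several steps. The road addresses the ring that can be bought (as 17) and leaves ring A unsolved, so it is a complement to a ring A synthesis and not a replacement.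
- Comparison: the chosen plan sets against the better convergence that its ring B costs no steps and that steps 9, 10 and 12 are routine depside operations.

**Alternative 2:** The cut is through the ring A C1–C2 and C4–C5 bonds with ring A at the cyclohexanedione level. Under alkoxide base the enolate of tert-butyl acetoacetate A5 would add to the β-carbon of ethyl 2-(benzyloxy)but-2-enoate A4, and the methyl ketone enolate would then close onto the ethyl ester to give dione A3. Dehydrogenation would give the resorcinol A6.
- Merits: two cheap components, and all six ring carbons and five substituents are placed in one flask. Benzylation of the 4-hydroxyl and methylation of the chelated 6-hydroxyl of A6 would reach 15 in about four steps, against seven in the chosen plan. On step count this road is shorter.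
- Weak points: A4 is a poor Michael acceptor (donor oxygen on the α-carbon, substituent on the β-carbon). The aromatisation needs an oxidant on an electron-rich 2-alkoxy-1,3-dione, and the classical halogenation–dehydrohalogenation tends to leave halogen at C5, whose reductive removal would also take the benzyl group. The 4- and 6-hydroxyls are distinguished only by chelation.
- Comparison: the chosen plan is longer, but each oxygen arrives differentiated and at the aromatic oxidation level with no oxidant.

**Alternative 3:** The cut is the ring A C5–C6 bond at the aromatic oxidation level. With an alkoxide base the methyl ketone enolate of the alkenylmalonate A8 would attack the cis ester carbonyl, lose alkoxide and tautomerise to the resorcinol ester A7.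
- Merits: no redox adjustment, and a short path: benzylation, methylation and ester hydrolysis would bring A7 to 16 in about four steps from A8.
- Weak points: A8 is a tetrasubstituted alkylidene malonate that would have to come from a Knoevenagel-type condensation on a ketone carbonyl of the strongly enolised diketone A9. Its doubly activated C3–H invites deconjugation and retro-condensation under the cyclisation base. The oxygens of A7 again differ only by chelation, and its methyl ester is flanked by two ortho substituents and hard to saponify.
- Comparison: if A8 were at hand this road would be shorter than the eight steps to 16. The chosen plan sets against this that each of its bond-forming steps has a close model and that it ends in an acid-labile ester.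

Key step: step 5

Remark: squaric acid, benzyl alcohol, tert-butyl but-2-ynoate, 2,4-dihydroxy-6-methylbenzaldehyde and orsellinic acid are taken as purchasable; dibenzyl squarate is made, not bought.

**Step 1**
Reactants: 1 squaric acid; 2 benzyl alcohol
Product: 3 dibenzyl squarate (3,4-bis(benzyloxy)cyclobut-3-ene-1,2-dione)
Conditions: BnOH (2.5 equiv in all), toluene, reflux, Dean–Stark trap
Reagents that add atoms: benzyl alcohol (second equivalent of 2), OCc1ccccc1
Why: Azeotropic Fischer-type esterification of a strongly acidic vinylogous diacid, which catalyses its own esterification; each of the two acidic hydroxyls takes up one molecule of benzyl alcohol, and removal of the two equivalents of water drives the reaction to the diester.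

**Step 2**
Reactants: 3 dibenzyl squarate
Product: 5 3-(benzyloxy)cyclobut-3-ene-1,2-dione, via 2,3-bis(benzyloxy)-4-hydroxycyclobut-2-en-1-one 4 (not isolated)
Conditions: LiAlH(OtBu)3, THF, −78 to −20 °C; then conc. HCl, CH2Cl2, rt
Reagents that add atoms: water, O
Why: The bulky hydride should reduce one squarate carbonyl only (1,2-reduction); acid then ionises the carbinol of 4, water re-adds at the benzyloxy-bearing end of the allyl cation and the hemiketal expels benzyl alcohol, the carbonyl transposition established for dialkyl squarates.

**Step 3**
Reactants: 6 tert-butyl but-2-ynoate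
Product: 7 tert-butyl (Z)-3-iodobut-2-enoate
Conditions: NaI, AcOH, 90 °C
Reagents that add atoms: sodium iodide, [Na+].[I-]
Why: Conjugate hydroiodination of an ynoate: iodide adds at C3 and the allenolate is protonated anti, so iodine and ester end up cis (Z); acetic acid is too weak to cleave the tert-butyl ester.

**Step 4**
Reactants: 7 tert-butyl (Z)-3-iodobut-2-enoate; 5 3-(benzyloxy)cyclobut-3-ene-1,2-dione
Product: 10 tert-butyl (Z)-3-[2-(benzyloxy)-1-[(tert-butyldimethylsilyl)oxy]-4-oxocyclobut-2-en-1-yl]but-2-enoate (racemic), via alkenylmagnesium chloride 8 (not isolated), via magnesium alkoxide 9 (not isolated)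
Conditions: iPrMgCl·LiCl, THF, −40 °C; then 5, THF, −78 °C; then TBSOTf, −78 to −30 °C
Reagents that add atoms: tert-butyldimethylsilyl trifluoromethanesulfonate, CC(C)(C)[Si](C)(C)OS(=O)(=O)C(F)(F)F
Why: Iodine–magnesium exchange gives the ester-chelated alkenyl Grignard reagent 8 with retention of geometry; it adds 1,2 to C2 of 5, the ketone carbonyl that is not part of the vinylogous ester, and the alkoxide 9 is O-silylated cold before it can attack the tert-butyl ester; the new carbinol centre forms racemic and is erased in step 5.

**Step 5**
Reactants: 10 tert-butyl (Z)-3-[2-(benzyloxy)-1-[(tert-butyldimethylsilyl)oxy]-4-oxocyclobut-2-en-1-yl]but-2-enoate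
Product: 13 tert-butyl 4-(benzyloxy)-3-[(tert-butyldimethylsilyl)oxy]-6-hydroxy-2-methylbenzoate, via dienylketene 11 (not isolated), via cyclohexadienone 12 (not isolated)
Conditions: toluene (degassed, 0.02 M), 110 °C
Reagents that add atoms: none
Why: Heating breaks the bond between the carbonyl carbon and the silyloxy-bearing carbon of the cyclobutenone in a thermal conrotatory 4π electrocyclic opening to the vinylketene 11. The one selectivity needed is torquoselectivity: the silyloxy donor on the breaking carbon rotates outward, which turns the butenoate arm inward, cis to the ketene. Ketene 11 is a hexatriene with the ketene carbon as one terminus, and a thermal disrotatory 6π electrocyclisation forms the C1–C6 bond and closes the six-membered carbocycle as cyclohexadienone 12. The ester at the other terminus points into the forming ring, but the sp-hybridised ketene carbon has no inward substituent to clash with it, so the closure should stay fast. Enolisation of 12, whose C1–H lies between a ketone and an ester, gives phenol 13. The closest known reaction is the thermal ring expansion of 4-alkenyl-4-silyloxycyclobutenones to hydroquinone monosilyl ethers (Moore rearrangement). No stereocentre is formed, and both the racemic carbinol centre and the alkene geometry of 10 are erased. The substitution order is fixed by connectivity: the four ring carbons of 10 become C6, C5, C4 and C3, and the butenoate supplies C2 with its methyl and C1 with its ester.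

**Step 6**
Reactants: 13 tert-butyl 4-(benzyloxy)-3-[(tert-butyldimethylsilyl)oxy]-6-hydroxy-2-methylbenzoate
Product: 14 tert-butyl 4-(benzyloxy)-3-[(tert-butyldimethylsilyl)oxy]-6-methoxy-2-methylbenzoate
Conditions: MeI, K2CO3, acetone (anhydrous), reflux
Reagents that add atoms: iodomethane, CI
Why: Williamson methylation of the only free hydroxyl; the chelated phenol needs carbonate and heat, and anhydrous acetone should leave the hindered aryl silyl ether (flanked by methyl and benzyloxy) in place.

**Step 7**
Reactants: 14 tert-butyl 4-(benzyloxy)-3-[(tert-butyldimethylsilyl)oxy]-6-methoxy-2-methylbenzoate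
Product: 15 tert-butyl 3,4-bis(benzyloxy)-6-methoxy-2-methylbenzoate
Conditions: CsF, BnBr, DMF, rt
Reagents that add atoms: benzyl bromide, BrCc1ccccc1
Why: Fluoride cleaves the aryl silyl ether and the caesium phenoxide is benzylated in the same flask (desilylative Williamson etherification); the tert-butyl ester and the methyl ether are inert.

**Step 8**
Reactants: 15 tert-butyl 3,4-bis(benzyloxy)-6-methoxy-2-methylbenzoate
Product: 16 3,4-bis(benzyloxy)-6-methoxy-2-methylbenzoic acid
Conditions: TFA, CH2Cl2 (1:4), 0 °C
Reagents that add atoms: none
Why: Acid-catalysed alkyl–oxygen cleavage of the tert-butyl ester with loss of isobutene, fast for a di-ortho-substituted benzoate; the one free ring position lies between two alkoxy groups and is shielded from tert-butylation, and the low temperature limits protodecarboxylation and benzyl ether loss.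

**Step 9**
Reactants: 16 3,4-bis(benzyloxy)-6-methoxy-2-methylbenzoic acid; 17 2,4-dihydroxy-6-methylbenzaldehyde
Product: 18 4-formyl-3-hydroxy-5-methylphenyl 3,4-bis(benzyloxy)-6-methoxy-2-methylbenzoate
Conditions: TFAA, toluene, rt
Reagents that add atoms: none
Why: Mixed trifluoroacetic anhydride activation, the classical depside esterification, suits the hindered electron-rich acid; of the two hydroxyls of 17 only the C4 hydroxyl is free, the C2 hydroxyl being hydrogen-bonded to the formyl group.

**Step 10**
Reactants: 18 4-formyl-3-hydroxy-5-methylphenyl 3,4-bis(benzyloxy)-6-methoxy-2-methylbenzoate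
Product: 19 4-{[3,4-bis(benzyloxy)-6-methoxy-2-methylbenzoyl]oxy}-2-hydroxy-6-methylbenzoic acid
Conditions: NaClO2, NaH2PO4, 2-methylbut-2-ene, t-BuOH/THF/H2O, 0 °C to rt
Reagents that add atoms: sodium chlorite, [Na+].[O-]Cl=O
Why: Pinnick oxidation takes the aldehyde to the acid under buffered conditions that leave the aryl ester and benzyl ethers alone; the alkene removes hypochlorous acid before it can chlorinate the phenolic ring.

**Step 11**
Reactants: 20 orsellinic acid
Product: 21 benzyl orsellinate (benzyl 2,4-dihydroxy-6-methylbenzoate)
Conditions: BnBr, KHCO3, DMF, rt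
Reagents that add atoms: benzyl bromide, BrCc1ccccc1
Why: Hydrogencarbonate deprotonates only the carboxylic acid, so SN2 benzylation gives the ester and leaves both phenols free.

**Step 12**
Reactants: 19 4-{[3,4-bis(benzyloxy)-6-methoxy-2-methylbenzoyl]oxy}-2-hydroxy-6-methylbenzoic acid; 21 benzyl orsellinate
Product: 22 benzyl 4-[(4-{[3,4-bis(benzyloxy)-6-methoxy-2-methylbenzoyl]oxy}-2-hydroxy-6-methylbenzoyl)oxy]-2-hydroxy-6-methylbenzoate
Conditions: TFAA, toluene, rt
Reagents that add atoms: none
Why: Second mixed-anhydride esterification at the unchelated C4 hydroxyl of 21; the ortho hydroxyl of 19 is hydrogen-bonded to its own carboxyl and should not be acylated.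

**Step 13**
Reactants: 22 benzyl 4-[(4-{[3,4-bis(benzyloxy)-6-methoxy-2-methylbenzoyl]oxy}-2-hydroxy-6-methylbenzoyl)oxy]-2-hydroxy-6-methylbenzoate
Product: 23 4-[(4-{[3,4-dihydroxy-6-methoxy-2-methylbenzoyl]oxy}-2-hydroxy-6-methylbenzoyl)oxy]-2-hydroxy-6-methylbenzoic acid (CNP0222366.0)
Conditions: H2 (1 atm), 10% Pd/C, EtOAc, rt
Reagents that add atoms: none
Why: Catalytic hydrogenolysis removes two benzyl ethers and one benzyl ester under neutral conditions that spare both depside esters and the methyl ether.

## Compound list

1 | squaric acid (3,4-dihydroxycyclobut-3-ene-1,2-dione) | OC1=C(O)C(=O)C1=O | starting material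
2 | benzyl alcohol | OCc1ccccc1 | starting material
3 | dibenzyl squarate (3,4-bis(benzyloxy)cyclobut-3-ene-1,2-dione) | O=C1C(=O)C(OCc2ccccc2)=C1OCc1ccccc1 | intermediate
4 | 2,3-bis(benzyloxy)-4-hydroxycyclobut-2-en-1-one (racemic) | O=C1C(OCc2ccccc2)=C(OCc2ccccc2)C1O | intermediate
5 | 3-(benzyloxy)cyclobut-3-ene-1,2-dione | O=C1C=C(OCc2ccccc2)C1=O | intermediate
6 | tert-butyl but-2-ynoate | CC#CC(=O)OC(C)(C)C | starting material
7 | tert-butyl (Z)-3-iodobut-2-enoate | C/C(I)=C/C(=O)OC(C)(C)C | intermediate
8 | [(Z)-4-(tert-butoxy)-4-oxobut-2-en-2-yl]magnesium chloride | C/C([Mg]Cl)=C/C(=O)OC(C)(C)C | intermediate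
9 | chloromagnesium alkoxide of tert-butyl (Z)-3-[2-(benzyloxy)-1-hydroxy-4-oxocyclobut-2-en-1-yl]but-2-enoate (racemic) | O=C1C=C(OCc2ccccc2)C1(O[Mg]Cl)/C(C)=C\C(=O)OC(C)(C)C | intermediate
10 | tert-butyl (Z)-3-[2-(benzyloxy)-1-[(tert-butyldimethylsilyl)oxy]-4-oxocyclobut-2-en-1-yl]but-2-enoate (racemic) | O=C1C=C(OCc2ccccc2)C1(O[Si](C)(C)C(C)(C)C)/C(C)=C\C(=O)OC(C)(C)C | intermediate
11 | tert-butyl (2Z,4Z)-5-(benzyloxy)-4-[(tert-butyldimethylsilyl)oxy]-3-methyl-7-oxohepta-2,4,6-trienoate (dienylketene) | O=C=C/C(OCc1ccccc1)=C(O[Si](C)(C)C(C)(C)C)\C(C)=C/C(=O)OC(C)(C)C | intermediate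
12 | tert-butyl 4-(benzyloxy)-3-[(tert-butyldimethylsilyl)oxy]-2-methyl-6-oxocyclohexa-2,4-diene-1-carboxylate (racemic) | O=C1C=C(OCc2ccccc2)C(O[Si](C)(C)C(C)(C)C)=C(C)C1C(=O)OC(C)(C)C | intermediate
13 | tert-butyl 4-(benzyloxy)-3-[(tert-butyldimethylsilyl)oxy]-6-hydroxy-2-methylbenzoate | Cc1c(O[Si](C)(C)C(C)(C)C)c(OCc2ccccc2)cc(O)c1C(=O)OC(C)(C)C | intermediate
14 | tert-butyl 4-(benzyloxy)-3-[(tert-butyldimethylsilyl)oxy]-6-methoxy-2-methylbenzoate | COc1cc(OCc2ccccc2)c(O[Si](C)(C)C(C)(C)C)c(C)c1C(=O)OC(C)(C)C | intermediate
15 | tert-butyl 3,4-bis(benzyloxy)-6-methoxy-2-methylbenzoate | COc1cc(OCc2ccccc2)c(OCc2ccccc2)c(C)c1C(=O)OC(C)(C)C | intermediate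
16 | 3,4-bis(benzyloxy)-6-methoxy-2-methylbenzoic acid | COc1cc(OCc2ccccc2)c(OCc2ccccc2)c(C)c1C(=O)O | intermediate
17 | 2,4-dihydroxy-6-methylbenzaldehyde | Cc1cc(O)cc(O)c1C=O | starting material
18 | 4-formyl-3-hydroxy-5-methylphenyl 3,4-bis(benzyloxy)-6-methoxy-2-methylbenzoate | COc1cc(OCc2ccccc2)c(OCc2ccccc2)c(C)c1C(=O)Oc1cc(C)c(C=O)c(O)c1 | intermediate
19 | 4-{[3,4-bis(benzyloxy)-6-methoxy-2-methylbenzoyl]oxy}-2-hydroxy-6-methylbenzoic acid | COc1cc(OCc2ccccc2)c(OCc2ccccc2)c(C)c1C(=O)Oc1cc(C)c(C(=O)O)c(O)c1 | intermediate
20 | orsellinic acid (2,4-dihydroxy-6-methylbenzoic acid) | Cc1cc(O)cc(O)c1C(=O)O | starting material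
21 | benzyl orsellinate (benzyl 2,4-dihydroxy-6-methylbenzoate) | Cc1cc(O)cc(O)c1C(=O)OCc1ccccc1 | intermediate
22 | benzyl 4-[(4-{[3,4-bis(benzyloxy)-6-methoxy-2-methylbenzoyl]oxy}-2-hydroxy-6-methylbenzoyl)oxy]-2-hydroxy-6-methylbenzoate | COc1cc(OCc2ccccc2)c(OCc2ccccc2)c(C)c1C(=O)Oc1cc(C)c(C(=O)Oc2cc(C)c(C(=O)OCc3ccccc3)c(O)c2)c(O)c1 | intermediate
23 | 4-[(4-{[3,4-dihydroxy-6-methoxy-2-methylbenzoyl]oxy}-2-hydroxy-6-methylbenzoyl)oxy]-2-hydroxy-6-methylbenzoic acid (CNP0222366.0) | COc1cc(O)c(O)c(C)c1C(=O)Oc1cc(C)c(C(=O)Oc2cc(C)c(C(=O)O)c(O)c2)c(O)c1 | target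

## Step count and least certain steps

Total: 13 steps. Longest linear sequence: 11 steps (1, 2, 4, 5, 6, 7, 8, 9, 10, 12, 13) from squaric acid.

**Step 5 (key step).** The most likely failure is slow 6π closure of ketene 11, because the ester at the alkene terminus points into the forming ring. The ketene would then be lost to dimerisation or to traces of nucleophile, and prolonged heating would also begin to cost the silyl ether. The fallback keeps the ring expansion but removes the terminal substituent and adds the carboxyl carbon afterwards; it sets out from 5 and returns at 16: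
- Isopropenylmagnesium bromide (CH2=C(CH3)MgBr) is added to 5 and the alkoxide silylated with TBSOTf, giving 3-(benzyloxy)-4-[(tert-butyldimethylsilyl)oxy]-4-(prop-1-en-2-yl)cyclobut-2-en-1-one F1.
- Thermolysis in toluene should give 3-(benzyloxy)-4-[(tert-butyldimethylsilyl)oxy]-5-methylphenol F2.
- Methylation (MeI, K2CO3) gives 1-(benzyloxy)-2-[(tert-butyldimethylsilyl)oxy]-5-methoxy-3-methylbenzene F3.
- CsF and BnBr give 1,2-bis(benzyloxy)-5-methoxy-3-methylbenzene F4.
- Vilsmeier–Haack formylation (POCl3, DMF) is expected at the position between methyl and methoxy, para to a benzyloxy group, the site at which orcinol ethers are formylated. It gives 3,4-bis(benzyloxy)-6-methoxy-2-methylbenzaldehyde F5.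
- Pinnick oxidation of F5 gives 16.

**Step 4.** The likely failure is lactonisation of alkoxide 9 onto the cis tert-butyl ester (spirobutenolide formation) before silylation is complete. Incomplete iodine–magnesium exchange or attack at the vinylogous ester carbonyl are lesser risks. The fallback removes the electrophile by using a carboxylate; it sets out from 7 and returns at 10:
- TFA cleaves 7 to (Z)-3-iodobut-2-enoic acid F6.
- Two equivalents of n-BuLi at −100 °C give lithium 3-lithiobut-2-enoate F7 (lithium cis to the carboxylate).
- F7 is added to 5 and the dianion treated with excess TBSOTf, giving the silyl ester tert-butyldimethylsilyl (Z)-3-[2-(benzyloxy)-1-[(tert-butyldimethylsilyl)oxy]-4-oxocyclobut-2-en-1-yl]but-2-enoate F8.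
- Mild aqueous work-up hydrolyses F8 to (Z)-3-[2-(benzyloxy)-1-[(tert-butyldimethylsilyl)oxy]-4-oxocyclobut-2-en-1-yl]but-2-enoic acid F9.
- O-tert-butyl-N,N′-diisopropylisourea converts F9 into 10.

**Step 2.** The reduction–transposition sequence is established for simple dialkyl squarates. With benzyl groups the likely failure is acid-promoted loss of both benzyl groups during the hydrochloric acid stage, with the product lost to the aqueous phase. The fallback runs the sequence on the isopropyl ester and introduces benzyl afterwards; it sets out from benzyl alcohol 2 together with commercial diisopropyl squarate F10 and returns at 5: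
- F10 is reduced with LiAlH(OtBu)3 and treated with HCl to give 3-isopropoxycyclobut-3-ene-1,2-dione F11.
- Aqueous HCl hydrolyses F11 to 3-hydroxycyclobut-3-ene-1,2-dione (semisquaric acid) F12.
- Azeotropic esterification of F12 with 2 in toluene, as in step 1, gives 5.

**Step 6.** The likely failure is partial cleavage of the aryl silyl ether by carbonate during the slow methylation of the chelated phenol, followed by methylation of the C3 oxygen as well. The fallback reverses the order and relies on chelation; it sets out from 13 and returns at 15:
- CsF with one equivalent of BnBr benzylates the unchelated C3 oxygen only, as in the selective alkylation of 2,5-dihydroxybenzoates, giving tert-butyl 3,4-bis(benzyloxy)-6-hydroxy-2-methylbenzoate F13.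
- Methylation of F13 (MeI, K2CO3) gives 15 with no silyl group left to lose.

**Step 12.** The likely failure is self-acylation of the hydroxy acid 19 through its ortho hydroxyl once the mixed anhydride is formed, or sluggish acylation of 21. The fallback caps that hydroxyl and changes the activation; it sets out from 18 and returns at 23:
- Mitsunobu benzylation of 18 (benzyl alcohol 2, PPh3, diisopropyl azodicarboxylate) gives 3-(benzyloxy)-4-formyl-5-methylphenyl 3,4-bis(benzyloxy)-6-methoxy-2-methylbenzoate F14.
- Pinnick oxidation gives 2-(benzyloxy)-4-{[3,4-bis(benzyloxy)-6-methoxy-2-methylbenzoyl]oxy}-6-methylbenzoic acid F15.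
- Carbodiimide coupling with 21 (dicyclohexylcarbodiimide, catalytic 4-dimethylaminopyridine) gives benzyl 4-[(2-(benzyloxy)-4-{[3,4-bis(benzyloxy)-6-methoxy-2-methylbenzoyl]oxy}-6-methylbenzoyl)oxy]-2-hydroxy-6-methylbenzoate F16.
- Hydrogenolysis of F16 over Pd/C gives 23.

## Further compounds

F1 | step 5 | 3-(benzyloxy)-4-[(tert-butyldimethylsilyl)oxy]-4-(prop-1-en-2-yl)cyclobut-2-en-1-one (racemic) | O=C1C=C(OCc2ccccc2)C1(O[Si](C)(C)C(C)(C)C)C(C)=C
F2 | step 5 | 3-(benzyloxy)-4-[(tert-butyldimethylsilyl)oxy]-5-methylphenol | Cc1cc(O)cc(OCc2ccccc2)c1O[Si](C)(C)C(C)(C)C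
F3 | step 5 | 1-(benzyloxy)-2-[(tert-butyldimethylsilyl)oxy]-5-methoxy-3-methylbenzene | COc1cc(C)c(O[Si](C)(C)C(C)(C)C)c(OCc2ccccc2)c1
F4 | step 5 | 1,2-bis(benzyloxy)-5-methoxy-3-methylbenzene | COc1cc(C)c(OCc2ccccc2)c(OCc2ccccc2)c1
F5 | step 5 | 3,4-bis(benzyloxy)-6-methoxy-2-methylbenzaldehyde | COc1cc(OCc2ccccc2)c(OCc2ccccc2)c(C)c1C=O
F6 | step 4 | (Z)-3-iodobut-2-enoic acid | C/C(I)=C/C(=O)O
F7 | step 4 | lithium 3-lithiobut-2-enoate (lithium cis to the carboxylate) | C/C([Li])=C/C(=O)O[Li]
F8 | step 4 | tert-butyldimethylsilyl (Z)-3-[2-(benzyloxy)-1-[(tert-butyldimethylsilyl)oxy]-4-oxocyclobut-2-en-1-yl]but-2-enoate (racemic) | O=C1C=C(OCc2ccccc2)C1(O[Si](C)(C)C(C)(C)C)/C(C)=C\C(=O)O[Si](C)(C)C(C)(C)C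
F9 | step 4 | (Z)-3-[2-(benzyloxy)-1-[(tert-butyldimethylsilyl)oxy]-4-oxocyclobut-2-en-1-yl]but-2-enoic acid (racemic) | O=C1C=C(OCc2ccccc2)C1(O[Si](C)(C)C(C)(C)C)/C(C)=C\C(=O)O
F10 | step 2 | diisopropyl squarate | CC(C)OC1=C(OC(C)C)C(=O)C1=O
F11 | step 2 | 3-isopropoxycyclobut-3-ene-1,2-dione | CC(C)OC1=CC(=O)C1=O
F12 | step 2 | 3-hydroxycyclobut-3-ene-1,2-dione (semisquaric acid) | OC1=CC(=O)C1=O
F13 | step 6 | tert-butyl 3,4-bis(benzyloxy)-6-hydroxy-2-methylbenzoate | Cc1c(OCc2ccccc2)c(OCc2ccccc2)cc(O)c1C(=O)OC(C)(C)C
F14 | step 12 | 3-(benzyloxy)-4-formyl-5-methylphenyl 3,4-bis(benzyloxy)-6-methoxy-2-methylbenzoate | COc1cc(OCc2ccccc2)c(OCc2ccccc2)c(C)c1C(=O)Oc1cc(C)c(C=O)c(OCc2ccccc2)c1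
F15 | step 12 | 2-(benzyloxy)-4-{[3,4-bis(benzyloxy)-6-methoxy-2-methylbenzoyl]oxy}-6-methylbenzoic acid | COc1cc(OCc2ccccc2)c(OCc2ccccc2)c(C)c1C(=O)Oc1cc(C)c(C(=O)O)c(OCc2ccccc2)c1
F16 | step 12 | benzyl 4-[(2-(benzyloxy)-4-{[3,4-bis(benzyloxy)-6-methoxy-2-methylbenzoyl]oxy}-6-methylbenzoyl)oxy]-2-hydroxy-6-methylbenzoate | COc1cc(OCc2ccccc2)c(OCc2ccccc2)c(C)c1C(=O)Oc1cc(C)c(C(=O)Oc2cc(C)c(C(=O)OCc3ccccc3)c(O)c2)c(OCc2ccccc2)c1
A1 | alternative 1 | benzyl lecanorate (benzyl 4-[(2,4-dihydroxy-6-methylbenzoyl)oxy]-2-hydroxy-6-methylbenzoate) | Cc1cc(O)cc(O)c1C(=O)Oc1cc(C)c(C(=O)OCc2ccccc2)c(O)c1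
A2 | alternative 1 | 6-(2,4-dioxopentyl)-2,2-dimethyl-4H-1,3-dioxin-4-one | CC(=O)CC(=O)CC1=CC(=O)OC(C)(C)O1
A3 | alternative 2 | tert-butyl 3-(benzyloxy)-2-methyl-4,6-dioxocyclohexane-1-carboxylate (mixture of diastereomers) | CC1C(OCc2ccccc2)C(=O)CC(=O)C1C(=O)OC(C)(C)C
A4 | alternative 2 | ethyl 2-(benzyloxy)but-2-enoate (alkene geometry not fixed) | CC=C(OCc1ccccc1)C(=O)OCC
A5 | alternative 2 | tert-butyl acetoacetate | CC(=O)CC(=O)OC(C)(C)C
A6 | alternative 2 | tert-butyl 3-(benzyloxy)-4,6-dihydroxy-2-methylbenzoate | Cc1c(OCc2ccccc2)c(O)cc(O)c1C(=O)OC(C)(C)C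
A7 | alternative 3 | methyl 3-(benzyloxy)-4,6-dihydroxy-2-methylbenzoate | COC(=O)c1c(C)c(OCc2ccccc2)c(O)cc1O
A8 | alternative 3 | dimethyl 2-[3-(benzyloxy)-4-oxopentan-2-ylidene]propanedioate | CC(=O)C(OCc1ccccc1)C(C)=C(C(=O)OC)C(=O)OC
A9 | alternative 3 | 3-(benzyloxy)pentane-2,4-dione | CC(=O)C(OCc1ccccc1)C(C)=O
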